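## Retrosynthetic overview

1. Ring numbering: C1 ketone, C2=C3, C4 tertiary carbinol carrying the (Z)-heptadec-10-enyl chain, C5 CH2, C6 secondary carbinol. The route rests on the C1(=O)–C2=C3 edge of the cyclohexenone ring. This edge is read as an ester carbon (C1, on C6) plus a plain vinyl group (C2=C3, on C4); the two are first joined twice (C1–C2 and C1–C3), and the surplus C1–C3 bond is then cut.
2. 30 ⇒ bis-silyl enone 29 ⇒ 3-chloroketone 28 ⇒ bicyclo[3.1.0]hexan-1-ol 27 (FeCl3 breaks the bond shared by the two rings) ⇒ acyclic vinyl ester 24 (intramolecular Kulinkovich reaction).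
3. 24 ⇒ tertiary allylic alcohol 19 ⇒ epoxy alcohol 17 (Sharpless epoxidation sets C4; zinc fragmentation of the derived iodide unveils C2=C3) ⇒ Z-allylic alcohol 16 ⇒ ynoate 12 + chain organocopper 14 (syn-carbocupration).
4. 12 ⇒ (R)-glycidol (brings C6) + ethyl propiolate; 14 ⇒ 10-bromodecan-1-ol + heptanal (Z-selective Wittig). The only alkene oxidation in the route is hydroxyl-directed, so the chain alkene never competes.
5. Ring order: the cyclopentane ring (C1, C3, C4, C5, C6) and the cyclopropane ring (C1, C2, C3) form in one flask in step 16; the six-membered ring appears in step 17.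

Key step: step 16

Remark: the face of ring fusion in 25–27 and the configuration of the C3–Cl centre in 28 are not controlled, and both are erased in steps 17 and 18. Compounds 25–27 are drawn as the isomer with the cyclopropane CH2 on the face of the two silyloxy groups, and 28 is drawn with C3 undefined.

Abbreviations: TBS = tert-butyldimethylsilyl, TES = triethylsilyl, PMB = 4-methoxybenzyl.

## Route

Step 1
Reactants: 1 10-bromodecan-1-ol
Product: 2 (10-hydroxydecyl)triphenylphosphonium bromide
Conditions: PPh3, MeCN, reflux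
Reagents that add atoms: triphenylphosphine, c1ccc(cc1)P(c1ccccc1)c1ccccc1
Why: SN2 quaternisation of the primary bromide by the phosphine gives the Wittig salt, and the remote hydroxyl does not interfere.

Step 2
Reactants: 2 (10-hydroxydecyl)triphenylphosphonium bromide, 3 heptanal
Product: 5 (Z)-heptadec-10-en-1-ol, via alkoxide ylide 4 (not isolated)
Conditions: NaN(SiMe3)2 (2.1 equiv), THF, 0 °C; then 3, −78 °C to rt
Reagents that add atoms: none
Why: Wittig olefination of a non-stabilised ylide with an aliphatic aldehyde under lithium-free kinetic control should give the Z-alkene through the cis-oxaphosphetane, the second equivalent of base only holding the hydroxyl as its alkoxide.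

Step 3
Reactants: 5 (Z)-heptadec-10-en-1-ol
Product: 6 (Z)-17-bromoheptadec-7-ene
Conditions: CBr4, PPh3, CH2Cl2, 0 °C
Reagents that add atoms: carbon tetrabromide, BrC(Br)(Br)Br
Why: Appel bromination replaces the primary hydroxyl by SN2 under neutral conditions that leave the Z-alkene untouched.

Step 4
Reactants: 7 (R)-glycidol
Product: 8 (S)-2-[(4-methoxybenzyloxy)methyl]oxirane
Conditions: NaH, PMBCl, n-Bu4NI (cat.), THF/DMF, 0 °C to rt
Reagents that add atoms: 4-methoxybenzyl chloride, COc1ccc(CCl)cc1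
Why: Williamson etherification of the primary alkoxide does not touch the stereocentre (the descriptor changes from R to S only through the CIP ranking), and the Payne rearrangement of this alkoxide is degenerate.

Step 5
Reactants: 8 (S)-2-[(4-methoxybenzyloxy)methyl]oxirane, 9 ethyl propiolate
Product: 11 ethyl (5S)-5-hydroxy-6-(4-methoxybenzyloxy)hex-2-ynoate, via lithium ethyl propiolate 10 (not isolated)
Conditions: 9, n-BuLi, THF, −78 °C; BF3·OEt2; then 8, −78 °C
Reagents that add atoms: none
Why: In this Yamaguchi–Hirao alkynylation the BF3-activated epoxide is opened by SN2 at its CH2 terminus, so the carbinol centre (future C6) is carried over unchanged and the epoxide CH2 becomes C5.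

Step 6
Reactants: 11 ethyl (5S)-5-hydroxy-6-(4-methoxybenzyloxy)hex-2-ynoate
Product: 12 ethyl (5S)-5-(tert-butyldimethylsilyloxy)-6-(4-methoxybenzyloxy)hex-2-ynoate
Conditions: TBSOTf, 2,6-lutidine, CH2Cl2, −78 to 0 °C
Reagents that add atoms: tert-butyldimethylsilyl triflate, CC(C)(C)[Si](C)(C)OS(=O)(=O)C(F)(F)F
Why: Silylation with a silyl triflate and a hindered base protects the secondary alcohol without offering a nucleophilic amine to the electrophilic ynoate.

Step 7
Reactants: 6 (Z)-17-bromoheptadec-7-ene, 12 ethyl (5S)-5-(tert-butyldimethylsilyloxy)-6-(4-methoxybenzyloxy)hex-2-ynoate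
Product: 15 ethyl (2Z,13Z)-3-[(2S)-2-(tert-butyldimethylsilyloxy)-3-(4-methoxybenzyloxy)propyl]icosa-2,13-dienoate, via Grignard reagent 13 (not isolated), via organocopper reagent 14 (not isolated)
Conditions: 6, Mg, THF, rt; CuBr·SMe2 (1 equiv per 13), THF, −40 °C; 12, −78 °C; aq NH4Cl at −78 °C
Reagents that add atoms: none
Why: Syn-carbocupration of a 2-ynoate puts the chain and the copper on the same side of the new alkene, and protonation in the cold, before any allenolate equilibration, should fix the 2Z geometry with the chain trans to the ester.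

Step 8
Reactants: 15 ethyl (2Z,13Z)-3-[(2S)-2-(tert-butyldimethylsilyloxy)-3-(4-methoxybenzyloxy)propyl]icosa-2,13-dienoate
Product: 16 (2Z,13Z)-3-[(2S)-2-(tert-butyldimethylsilyloxy)-3-(4-methoxybenzyloxy)propyl]icosa-2,13-dien-1-ol
Conditions: i-Bu2AlH (2.5 equiv), CH2Cl2, −78 to −20 °C
Reagents that add atoms: none
Why: 1,2-Reduction of the enoate with i-Bu2AlH gives the allylic alcohol with the alkene geometry, both ethers and the chain alkene intact.

Step 9
Reactants: 16 (2Z,13Z)-3-[(2S)-2-(tert-butyldimethylsilyloxy)-3-(4-methoxybenzyloxy)propyl]icosa-2,13-dien-1-ol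
Product: 17 {(2S,3R)-3-[(2S)-2-(tert-butyldimethylsilyloxy)-3-(4-methoxybenzyloxy)propyl]-3-[(Z)-heptadec-10-en-1-yl]oxiran-2-yl}methanol
Conditions: Ti(OiPr)4 (0.2 equiv), L-(+)-diethyl tartrate (0.24 equiv), t-BuOOH (decane), 4 Å MS, CH2Cl2, −20 °C
Reagents that add atoms: tert-butyl hydroperoxide, CC(C)(C)OO
Why: In the Katsuki–Sharpless epoxidation the titanium-bound allylic alkoxide is oxidised on the face dictated by L-(+)-tartrate (the sense known for nerol-type 3,3-disubstituted Z-allylic alcohols), which sets C4 as R, while the chain alkene has no directing hydroxyl and stays out.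

Step 10
Reactants: 17 {(2S,3R)-3-[(2S)-2-(tert-butyldimethylsilyloxy)-3-(4-methoxybenzyloxy)propyl]-3-[(Z)-heptadec-10-en-1-yl]oxiran-2-yl}methanol
Product: 18 (2R,3R)-2-[(2S)-2-(tert-butyldimethylsilyloxy)-3-(4-methoxybenzyloxy)propyl]-2-[(Z)-heptadec-10-en-1-yl]-3-(iodomethyl)oxirane
Conditions: PPh3, imidazole, I2 (premixed), CH2Cl2, 0 °C
Reagents that add atoms: iodine, [I][I]
Why: Garegg–Samuelsson (Appel-type) iodination converts the primary alcohol by SN2 under imidazole-buffered conditions that spare the trisubstituted epoxide, and no stereocentre is touched (the descriptor at the CH carbon changes by ranking only).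

Step 11
Reactants: 18 (2R,3R)-2-[(2S)-2-(tert-butyldimethylsilyloxy)-3-(4-methoxybenzyloxy)propyl]-2-[(Z)-heptadec-10-en-1-yl]-3-(iodomethyl)oxirane
Product: 19 (2S,4R,14Z)-2-(tert-butyldimethylsilyloxy)-4-ethenyl-1-(4-methoxybenzyloxy)henicos-14-en-4-ol
Conditions: activated Zn dust, EtOH, 70 °C
Reagents that add atoms: none
Why: Reductive fragmentation of a 2,3-epoxy iodide (zinc insertion, then beta-elimination with epoxide opening, as in the epoxygeraniol-to-linalool transposition) breaks only the C3–O bond, so the C4–O bond keeps its configuration while the vinyl group C2=C3 appears.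

Step 12
Reactants: 19 (2S,4R,14Z)-2-(tert-butyldimethylsilyloxy)-4-ethenyl-1-(4-methoxybenzyloxy)henicos-14-en-4-ol
Product: 20 TES ether of 19 at the C4 oxygen
Conditions: TESOTf, 2,6-lutidine, CH2Cl2, −78 to 0 °C
Reagents that add atoms: triethylsilyl triflate, CC[Si](CC)(CC)OS(=O)(=O)C(F)(F)F
Why: A silyl triflate is reactive enough for the hindered tertiary allylic alcohol, and capping it now prevents gamma-lactonisation once C1 is raised to the ester level.

Step 13
Reactants: 20 TES ether of 19
Product: 21 (2S,4R,14Z)-2-(tert-butyldimethylsilyloxy)-4-ethenyl-4-(triethylsilyloxy)henicos-14-en-1-ol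
Conditions: DDQ, CH2Cl2/pH 7 buffer, 0 °C
Reagents that add atoms: none
Why: Oxidative cleavage of the PMB ether by hydride abstraction with DDQ is specific for the electron-rich benzyl group, and the neutral medium leaves both silyl ethers in place and both alkenes alone.

Step 14
Reactants: 21 (2S,4R,14Z)-2-(tert-butyldimethylsilyloxy)-4-ethenyl-4-(triethylsilyloxy)henicos-14-en-1-ol
Product: 23 (2S,4R,14Z)-2-(tert-butyldimethylsilyloxy)-4-ethenyl-4-(triethylsilyloxy)henicos-14-enoic acid, via aldehyde 22 (not isolated)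
Conditions: TEMPO (cat.), PhI(OAc)2, MeCN/pH 7 buffer, rt
Reagents that add atoms: water, O
Why: Oxoammonium-mediated oxidation takes the primary alcohol through the aldehyde hydrate to the acid without attacking alkenes and without a base that could epimerise C6.

Step 15
Reactants: 23 (2S,4R,14Z)-2-(tert-butyldimethylsilyloxy)-4-ethenyl-4-(triethylsilyloxy)henicos-14-enoic acid
Product: 24 methyl (2S,4R,14Z)-2-(tert-butyldimethylsilyloxy)-4-ethenyl-4-(triethylsilyloxy)henicos-14-enoate
Conditions: Me3SiCHN2, PhMe/MeOH, 0 °C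
Reagents that add atoms: (trimethylsilyl)diazomethane, C[Si](C)(C)C=[N+]=[N-]
Why: O-Methylation of the carboxylic acid by the diazoalkane is fast and neutral, so neither silyl ether nor the alpha-stereocentre is at risk.

Step 16
Reactants: 24 methyl (2S,4R,14Z)-2-(tert-butyldimethylsilyloxy)-4-ethenyl-4-(triethylsilyloxy)henicos-14-enoate
Product: 27 (1S,2S,4R,5S)-2-(tert-butyldimethylsilyloxy)-4-[(Z)-heptadec-10-en-1-yl]-4-(triethylsilyloxy)bicyclo[3.1.0]hexan-1-ol, via titanacyclopropane 25 (not isolated), via titanium homoenolate 26 (not isolated)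
Conditions: Ti(OiPr)4 (1.2 equiv), c-C5H9MgCl (4.5 equiv, syringe pump), THF (0.03 M), 0 °C to rt
Reagents that add atoms: none
Why: Two equivalents of c-C5H9MgCl reduce Ti(OiPr)4 to the divalent titanium–cyclopentene complex, which passes the metal on to the only monosubstituted alkene of 24 to give 25; this is the olefin-exchange form of the intramolecular Kulinkovich hydroxycyclopropanation, known for hex-5-enoates. The Ti–C3 bond of 25 adds to the C1 ester carbonyl in a 5-exo-trig closure that forms C1–C3 and the cyclopentane ring, methoxide is expelled to leave ketone 26, and its C2–Ti bond adds to the C1 ketone in a 3-exo-trig closure that forms C1–C2 and the cyclopropane ring (the opposite order of the two additions would end at the same bicycle). The new stereocentres C1 and C3 are tied to each other by the obligatory cis fusion, and their sense relative to C4 is decided by which vinyl face binds titanium, the expected preference placing C2 next to the C4 oxygen rather than next to the C4 alkyl chain. That sense is of no consequence, because C1 and C3 both become planar in steps 17 and 18, while C4 has no hydrogen to lose and C6 is alpha to a ketone only in the short-lived 26. The step needs titanation of the terminal vinyl group in preference to the chain alkene, secured because a 1,2-disubstituted alkene does not displace cyclopentene from titanium, and it needs the ester to meet titanium rather than free Grignard reagent, secured by slow addition and by the sluggishness of the hindered cyclopentene complex toward esters. It also needs ring closure to outrun loss of the C4 oxygen, for which the poor leaving ability of a silyloxide and the short tether speak.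

Step 17
Reactants: 27 (1S,2S,4R,5S)-2-(tert-butyldimethylsilyloxy)-4-[(Z)-heptadec-10-en-1-yl]-4-(triethylsilyloxy)bicyclo[3.1.0]hexan-1-ol
Product: 28 (2S,4R,5RS)-2-(tert-butyldimethylsilyloxy)-5-chloro-4-[(Z)-heptadec-10-en-1-yl]-4-(triethylsilyloxy)cyclohexan-1-one
Conditions: FeCl3 (2.5 equiv), pyridine (1.2 equiv), DMF, 0 °C
Reagents that add atoms: FeCl3 (iron trichloride), Cl[Fe](Cl)Cl
Why: In this oxidative ring expansion of a bicyclic cyclopropanol, trivalent iron takes one electron to give the cyclopropyloxy radical, strain release breaks the shared C1–C3 bond because that gives the secondary ring radical at C3 rather than a primary one, a second FeCl3 hands chlorine to C3, and pyridine takes up the HCl that would threaten the silyl ethers.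

Step 18
Reactants: 28 (2S,4R,5RS)-2-(tert-butyldimethylsilyloxy)-5-chloro-4-[(Z)-heptadec-10-en-1-yl]-4-(triethylsilyloxy)cyclohexan-1-one
Product: 29 (4R,6S)-6-(tert-butyldimethylsilyloxy)-4-[(Z)-heptadec-10-en-1-yl]-4-(triethylsilyloxy)cyclohex-2-en-1-one
Conditions: NaOAc, MeOH, rt to 40 °C
Reagents that add atoms: none
Why: E1cB dehydrochlorination of the beta-chloro ketone removes a C2 proton and expels chloride from C3 whatever its configuration, with a base too weak to epimerise C6.

Step 19
Reactants: 29 (4R,6S)-6-(tert-butyldimethylsilyloxy)-4-[(Z)-heptadec-10-en-1-yl]-4-(triethylsilyloxy)cyclohex-2-en-1-one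
Product: 30 (4R,6S)-4-[(Z)-heptadec-10-en-1-yl]-4,6-dihydroxycyclohex-2-en-1-one
Conditions: HF·pyridine, pyridine, THF, 0 °C to rt
Reagents that add atoms: none
Why: Fluoride-driven desilylation in a buffered, slightly acidic medium frees both carbinols and avoids the epimerisation and the dehydration to a catechol that a basic fluoride source could start in a 4,6-dihydroxycyclohexenone.

## Compound list

1 | 10-bromodecan-1-ol | OCCCCCCCCCCBr | starting material
2 | (10-hydroxydecyl)triphenylphosphonium bromide | OCCCCCCCCCC[P+](c1ccccc1)(c1ccccc1)c1ccccc1.[Br-] | intermediate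
3 | heptanal | CCCCCCC=O | starting material
4 | sodium 10-(triphenylphosphoranylidene)decan-1-olate (alkoxide ylide) | [Na+].[O-]CCCCCCCCCC=P(c1ccccc1)(c1ccccc1)c1ccccc1 | intermediate
5 | (Z)-heptadec-10-en-1-ol | CCCCCC/C=C\CCCCCCCCCO | intermediate
6 | (Z)-17-bromoheptadec-7-ene | CCCCCC/C=C\CCCCCCCCCBr | intermediate
7 | (R)-glycidol | OC[C@@H]1CO1 | starting material
8 | (S)-2-[(4-methoxybenzyloxy)methyl]oxirane | COc1ccc(COC[C@@H]2CO2)cc1 | intermediate
9 | ethyl propiolate | C#CC(=O)OCC | starting material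
10 | lithium ethyl propiolate | [Li]C#CC(=O)OCC | intermediate
11 | ethyl (5S)-5-hydroxy-6-(4-methoxybenzyloxy)hex-2-ynoate | COc1ccc(COC[C@@H](O)CC#CC(=O)OCC)cc1 | intermediate
12 | ethyl (5S)-5-(tert-butyldimethylsilyloxy)-6-(4-methoxybenzyloxy)hex-2-ynoate | COc1ccc(COC[C@@H](O[Si](C)(C)C(C)(C)C)CC#CC(=O)OCC)cc1 | intermediate
13 | (Z)-heptadec-10-enylmagnesium bromide | CCCCCC/C=C\CCCCCCCCC[Mg]Br | intermediate
14 | (Z)-heptadec-10-enylcopper (as its MgBr2 complex) | CCCCCC/C=C\CCCCCCCCC[Cu] | intermediate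
15 | ethyl (2Z,13Z)-3-[(2S)-2-(tert-butyldimethylsilyloxy)-3-(4-methoxybenzyloxy)propyl]icosa-2,13-dienoate | CCOC(=O)/C=C(/CCCCCCCCC/C=C\CCCCCC)C[C@H](O[Si](C)(C)C(C)(C)C)COCc1ccc(OC)cc1 | intermediate
16 | (2Z,13Z)-3-[(2S)-2-(tert-butyldimethylsilyloxy)-3-(4-methoxybenzyloxy)propyl]icosa-2,13-dien-1-ol | OC/C=C(/CCCCCCCCC/C=C\CCCCCC)C[C@H](O[Si](C)(C)C(C)(C)C)COCc1ccc(OC)cc1 | intermediate
17 | {(2S,3R)-3-[(2S)-2-(tert-butyldimethylsilyloxy)-3-(4-methoxybenzyloxy)propyl]-3-[(Z)-heptadec-10-en-1-yl]oxiran-2-yl}methanol | OC[C@@H]1O[C@]1(CCCCCCCCC/C=C\CCCCCC)C[C@H](O[Si](C)(C)C(C)(C)C)COCc1ccc(OC)cc1 | intermediate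
18 | (2R,3R)-2-[(2S)-2-(tert-butyldimethylsilyloxy)-3-(4-methoxybenzyloxy)propyl]-2-[(Z)-heptadec-10-en-1-yl]-3-(iodomethyl)oxirane | IC[C@@H]1O[C@]1(CCCCCCCCC/C=C\CCCCCC)C[C@H](O[Si](C)(C)C(C)(C)C)COCc1ccc(OC)cc1 | intermediate
19 | (2S,4R,14Z)-2-(tert-butyldimethylsilyloxy)-4-ethenyl-1-(4-methoxybenzyloxy)henicos-14-en-4-ol | C=C[C@@](O)(CCCCCCCCC/C=C\CCCCCC)C[C@H](O[Si](C)(C)C(C)(C)C)COCc1ccc(OC)cc1 | intermediate
20 | (2S,4R,14Z)-2-(tert-butyldimethylsilyloxy)-4-ethenyl-1-(4-methoxybenzyloxy)-4-(triethylsilyloxy)henicos-14-ene | C=C[C@@](O[Si](CC)(CC)CC)(CCCCCCCCC/C=C\CCCCCC)C[C@H](O[Si](C)(C)C(C)(C)C)COCc1ccc(OC)cc1 | intermediate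
21 | (2S,4R,14Z)-2-(tert-butyldimethylsilyloxy)-4-ethenyl-4-(triethylsilyloxy)henicos-14-en-1-ol | C=C[C@@](O[Si](CC)(CC)CC)(CCCCCCCCC/C=C\CCCCCC)C[C@H](O[Si](C)(C)C(C)(C)C)CO | intermediate
22 | (2S,4R,14Z)-2-(tert-butyldimethylsilyloxy)-4-ethenyl-4-(triethylsilyloxy)henicos-14-enal | C=C[C@@](O[Si](CC)(CC)CC)(CCCCCCCCC/C=C\CCCCCC)C[C@H](O[Si](C)(C)C(C)(C)C)C=O | intermediate
23 | (2S,4R,14Z)-2-(tert-butyldimethylsilyloxy)-4-ethenyl-4-(triethylsilyloxy)henicos-14-enoic acid | C=C[C@@](O[Si](CC)(CC)CC)(CCCCCCCCC/C=C\CCCCCC)C[C@H](O[Si](C)(C)C(C)(C)C)C(=O)O | intermediate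
24 | methyl (2S,4R,14Z)-2-(tert-butyldimethylsilyloxy)-4-ethenyl-4-(triethylsilyloxy)henicos-14-enoate | COC(=O)[C@@H](O[Si](C)(C)C(C)(C)C)C[C@@](O[Si](CC)(CC)CC)(C=C)CCCCCCCCC/C=C\CCCCCC | intermediate
25 | diisopropoxytitanacyclopropane of 24 (Ti bridging C2 and C3) | COC(=O)[C@@H](O[Si](C)(C)C(C)(C)C)C[C@@](O[Si](CC)(CC)CC)([C@H]1C[Ti]1(OC(C)C)OC(C)C)CCCCCCCCC/C=C\CCCCCC | intermediate
26 | cyclopentanone (ring C1, C3, C4, C5, C6) carrying C2H2–Ti(OMe)(OiPr)2 on C3 | O=C1[C@@H](O[Si](C)(C)C(C)(C)C)C[C@](O[Si](CC)(CC)CC)(CCCCCCCCC/C=C\CCCCCC)[C@H]1C[Ti](OC)(OC(C)C)OC(C)C | intermediate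
27 | (1S,2S,4R,5S)-2-(tert-butyldimethylsilyloxy)-4-[(Z)-heptadec-10-en-1-yl]-4-(triethylsilyloxy)bicyclo[3.1.0]hexan-1-ol | O[C@@]12C[C@@H]1[C@@](O[Si](CC)(CC)CC)(CCCCCCCCC/C=C\CCCCCC)C[C@@H]2O[Si](C)(C)C(C)(C)C | intermediate
28 | (2S,4R,5RS)-2-(tert-butyldimethylsilyloxy)-5-chloro-4-[(Z)-heptadec-10-en-1-yl]-4-(triethylsilyloxy)cyclohexan-1-one | O=C1CC(Cl)[C@@](O[Si](CC)(CC)CC)(CCCCCCCCC/C=C\CCCCCC)C[C@@H]1O[Si](C)(C)C(C)(C)C | intermediate
29 | (4R,6S)-6-(tert-butyldimethylsilyloxy)-4-[(Z)-heptadec-10-en-1-yl]-4-(triethylsilyloxy)cyclohex-2-en-1-one | O=C1C=C[C@@](O[Si](CC)(CC)CC)(CCCCCCCCC/C=C\CCCCCC)C[C@@H]1O[Si](C)(C)C(C)(C)C | intermediate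
30 | (4R,6S)-4-[(Z)-heptadec-10-en-1-yl]-4,6-dihydroxycyclohex-2-en-1-one | CCCCCC/C=C\CCCCCCCCC[C@]1(O)C=CC(=O)[C@@H](O)C1 | target

## Step count

Total step count: 19.
Longest linear sequence: 16 steps (steps 1–3 or steps 4–6, then steps 7–19).

## Steps most likely to fail

**Step 16.** Transfer of titanium from cyclopentene to a vinyl group that sits on a fully substituted carbon may be too slow. The ester would then be consumed by the Grignard reagent, or the alkene complex may expel the C4 silyloxide before it cyclises.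

The fallback sets out from 24 and comes back at 29.
- Aminolysis of the ester with MeNHOMe·HCl and i-PrMgCl (THF, −20 °C) should give the Weinreb amide F1.
- Vinylmagnesium bromide should convert it into the vinyl ketone F2.
- Ring-closing metathesis with the second-generation Grubbs catalyst (CH2Cl2, reflux, high dilution) should join the two terminal alkenes directly as C2=C3. The internal chain alkene is the slower metathesis partner.
- This bypasses 27 and 28.

**Step 17.** The Lewis-acidic iron chloride and the HCl it releases may strip the tertiary triethylsilyl ether, and chlorine transfer to the hindered C3 radical next to the quaternary C4 may be inefficient.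

The fallback sets out from 27 and comes back at 29.
- Oxidation with Fe(NO3)3·9H2O in DMF in the presence of 1,4-cyclohexadiene ends the same strain-driven ring expansion by hydrogen transfer instead of halogen transfer. It should give the saturated ketone F3.
- Kinetic deprotonation at the unhindered C2 with LiN(SiMe3)2 and trapping with Me3SiCl (THF, −78 °C) should give the silyl enol ether F4.
- Saegusa–Ito dehydrogenation with Pd(OAc)2 in MeCN should install C2=C3.

**Step 9.** The substituent cis to the carbinol is branched at its second carbon, which may slow the epoxidation and lower its facial selectivity. Any geometric leakage from step 7 would also translate directly into the wrong C4 configuration.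

The fallback sets out from 12 and comes back at 19. It builds the geometric isomer in which the unbranched chain is the cis substituent.
- i-Bu2AlH reduces 12 to the propargylic alcohol F5.
- Chelate-controlled trans-hydroalumination with NaAlH2(OCH2CH2OMe)2, followed by I2, should give the (Z)-iodoalkenol F6.
- Negishi coupling (Pd(dppf)Cl2 cat., THF) with an excess of the alkylzinc bromide F7, made from Grignard reagent 13 and ZnBr2, should give the (2E)-allylic alcohol F8 with retention.
- Katsuki–Sharpless epoxidation with D-(−)-diethyl tartrate should then deliver the epoxy alcohol F9, which has the same R configuration at C4.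
- PPh3/imidazole/I2 gives the epoxy iodide F10, and Zn in EtOH fragments it to 19, the differing epoxide CH centre being destroyed.

## Further compounds

F1 | step 16 | (2S,4R,14Z)-2-(tert-butyldimethylsilyloxy)-4-ethenyl-N-methoxy-N-methyl-4-(triethylsilyloxy)henicos-14-enamide | CON(C)C(=O)[C@@H](O[Si](C)(C)C(C)(C)C)C[C@@](O[Si](CC)(CC)CC)(C=C)CCCCCCCCC/C=C\CCCCCC
F2 | step 16 | (4S,6R,16Z)-4-(tert-butyldimethylsilyloxy)-6-ethenyl-6-(triethylsilyloxy)tricosa-1,16-dien-3-one | C=CC(=O)[C@@H](O[Si](C)(C)C(C)(C)C)C[C@@](O[Si](CC)(CC)CC)(C=C)CCCCCCCCC/C=C\CCCCCC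
F3 | step 17 | (2S,4S)-2-(tert-butyldimethylsilyloxy)-4-[(Z)-heptadec-10-en-1-yl]-4-(triethylsilyloxy)cyclohexan-1-one | O=C1CC[C@@](O[Si](CC)(CC)CC)(CCCCCCCCC/C=C\CCCCCC)C[C@@H]1O[Si](C)(C)C(C)(C)C
F4 | step 17 | (4S,6S)-6-(tert-butyldimethylsilyloxy)-4-[(Z)-heptadec-10-en-1-yl]-4-(triethylsilyloxy)-1-(trimethylsilyloxy)cyclohex-1-ene | C[Si](C)(C)OC1=CC[C@@](O[Si](CC)(CC)CC)(CCCCCCCCC/C=C\CCCCCC)C[C@@H]1O[Si](C)(C)C(C)(C)C
F5 | step 9 | (5S)-5-(tert-butyldimethylsilyloxy)-6-(4-methoxybenzyloxy)hex-2-yn-1-ol | OCC#CC[C@H](O[Si](C)(C)C(C)(C)C)COCc1ccc(OC)cc1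
F6 | step 9 | (2Z,5S)-5-(tert-butyldimethylsilyloxy)-3-iodo-6-(4-methoxybenzyloxy)hex-2-en-1-ol | OC/C=C(\I)C[C@H](O[Si](C)(C)C(C)(C)C)COCc1ccc(OC)cc1
F7 | step 9 | (Z)-heptadec-10-enylzinc bromide | CCCCCC/C=C\CCCCCCCCC[Zn]Br
F8 | step 9 | (2E,13Z)-3-[(2S)-2-(tert-butyldimethylsilyloxy)-3-(4-methoxybenzyloxy)propyl]icosa-2,13-dien-1-ol | OC/C=C(\CCCCCCCCC/C=C\CCCCCC)C[C@H](O[Si](C)(C)C(C)(C)C)COCc1ccc(OC)cc1
F9 | step 9 | {(2R,3R)-3-[(2S)-2-(tert-butyldimethylsilyloxy)-3-(4-methoxybenzyloxy)propyl]-3-[(Z)-heptadec-10-en-1-yl]oxiran-2-yl}methanol | OC[C@H]1O[C@]1(CCCCCCCCC/C=C\CCCCCC)C[C@H](O[Si](C)(C)C(C)(C)C)COCc1ccc(OC)cc1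
F10 | step 9 | (2R,3S)-2-[(2S)-2-(tert-butyldimethylsilyloxy)-3-(4-methoxybenzyloxy)propyl]-2-[(Z)-heptadec-10-en-1-yl]-3-(iodomethyl)oxirane | IC[C@H]1O[C@]1(CCCCCCCCC/C=C\CCCCCC)C[C@H](O[Si](C)(C)C(C)(C)C)COCc1ccc(OC)cc1
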